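Assumptions: natural (+)-carnosic acid (bulk rosemary antioxidant) counts as a commercial starting material. Abietane/icetexane numbering is used throughout (C5, C7, C10, C20 and so on).

## Retrosynthetic overview
1. 10 ⇒ 9: the ring C quinone is made last, by 4-electron oxidation of the 11,12-dimethoxyarene (C14–O formed, 11-O-methyl lost).
2. 9 ⇒ 8: one light-driven step. A C20 radical undergoes a 1,2-aryl shift (C9–C20 made, C9–C10 cut, ring B 6→7). The resulting C10 cation takes up water, and the 10β-OH closes on C7=O to form the oxa-bridge.
3. 8 ⇒ 6 ⇒ 1: C20–OH activation. The 7-oxo-20-ol comes from carnosic acid by O-methylation, C7 oxidation, hydride reduction and selective benzylic re-oxidation.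
4. Ring order: A and C (with C5 and C10) are bought in 1, then B is expanded, then the tetrahydrofuran bridge forms, then the quinone.

## Route

**Step 1**
Reactants: 1 (+)-carnosic acid; 2 iodomethane
Product: 3 methyl 11,12-dimethoxyabieta-8,11,13-trien-20-oate (5S,10R; 5α-H, 10β-CO2Me)
Conditions: MeI (6 equiv), K2CO3, degassed DMF, Ar, 45 °C
Reagents that add atoms: iodomethane, CI (3 × CH3)
Why: Exhaustive Williamson/carboxylate SN2 methylation masks the air-sensitive catechol and the acid in one operation, and no stereocentre is touched.

**Step 2**
Reactants: 3
Product: 4 methyl 11,12-dimethoxy-7-oxoabieta-8,11,13-trien-20-oate (5S,10R)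
Conditions: CrO3, AcOH/H2O, rt
Reagents that add atoms: chromium trioxide, O=[Cr](=O)=O (one O)
Why: This is the classical Cr(VI) benzylic oxidation of abietatriene aryl ethers; C7 is the only benzylic CH2 and lies para to the 12-OMe, and C5 is β to the new ketone so it cannot epimerise.

**Step 3**
Reactants: 4
Product: 5 11,12-dimethoxyabieta-8,11,13-triene-7,20-diol (5S,10R; C7 epimer mixture, erased in step 4)
Conditions: LiAlH4 (5 equiv), THF, reflux; Rochelle-salt work-up (no acid)
Reagents that add atoms: none
Why: Hydride reduction takes the hindered neopentyl ester to CH2OH (the ketone is unavoidably reduced too), and the neutral work-up prevents ionisation of the p-methoxybenzylic alcohol.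

**Step 4**
Reactants: 5
Product: 6 20-hydroxy-11,12-dimethoxyabieta-8,11,13-trien-7-one (5S,10R)
Conditions: activated MnO2 (20 equiv), CH2Cl2, rt
Reagents that add atoms: none
Why: MnO2 oxidises only the benzylic alcohol and leaves the saturated neopentyl C20–OH alone.

**Step 5**
Reactants: 6; 7 pentafluorophenyl chlorothionoformate
Product: 8 O-(11,12-dimethoxy-7-oxoabieta-8,11,13-trien-20-yl) O-pentafluorophenyl thionocarbonate (5S,10R)
Conditions: 7 (1.5 equiv), DMAP (2 equiv), CH2Cl2, 0 °C → rt
Reagents that add atoms: pentafluorophenyl chlorothionoformate, S=C(Cl)Oc1c(F)c(F)c(F)c(F)c1F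
Why: DMAP-catalysed O-thioacylation gives the Barton–McCombie derivative designed for primary alcohols; it is neutral, does not ionise at rt and is easily reduced.

**Step 6 (key step)**
Reactants: 8 (plus water)
Product: 9 (5S,7S,10S)-7β,10β-epoxy-7-hydroxy-11,12-dimethoxy-9(10→20)abeo-abieta-8,11,13-triene (icetexane hemiketal; 5α-H)
Conditions: fac-Ir(ppy)3 (2 mol %), acetone/H2O 4:1 (0.02 M), Ar (freeze–pump–thaw), 450 nm LED, 35 °C
Reagents that add atoms: water, O
Why: Proposed new method: redox-neutral photoredox deoxygenative 1,2-aryl-shift ring expansion with radical–polar crossover; *Ir(III) (−1.7 V) reduces the C=S group and loss of C6F5O⁻ and COS gives the neopentyl C20 radical, whose axial orbital sits over C9; 3-exo ipso attack gives a spiro-cyclohexadienyl radical stabilised by the C7 ketone on C8 and by the 11-OMe, and this opens by C9–C10 cleavage to the tertiary C10 radical, forming C9–C20 and the seven-membered ring; only this tertiary radical (about +0.1 V) is oxidisable by Ir(IV) (+0.77 V), which drains the equilibrium and closes the catalytic cycle; water then attacks the C10 cation from the β face, because the benzocycloheptenone folds under the α face (the fold that keeps C7 anti to quaternary C4), which is the same sense as anti-opening of a phenonium ion, so C10 is relayed from the bought C5 and C10 centres; the 10β-OH adds to C7=O, and the bridge geometry fixes C7; acetone is used instead of MeCN to avoid Ritter capture; the closest known reaction types are Barton–McCombie fragmentation and photoredox reduction of thiocarbonyl esters, the neophyl rearrangement, photoredox radical–polar crossover of redox-active esters, and the ionic abietane→icetexane shift.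

**Step 7**
Reactants: 9 (plus water)
Product: 10 (+)-komaroviquinone (5S,7S,10S)
Conditions: (NH4)2Ce(NO3)6 (5 equiv), MeCN/H2O 2:1, 0 °C, amber glassware
Reagents that add atoms: water, O
Why: In this CAN oxidative demethylation the arene radical cation is hydroxylated at its only free position C14 (para to the 11-OMe), and the resulting 4-methoxyphenol is oxidised with loss of MeOH to the 12-methoxy-11,14-quinone; the hemiketal and all three stereocentres are untouched, and light is excluded because the product is photolabile.

## Compound list
| No. | Name | SMILES | Role |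
|---|---|---|---|
| 1 | (+)-carnosic acid | CC(C)c1c(O)c(O)c2c(c1)CC[C@@H]3[C@@]2(CCCC3(C)C)C(=O)O | starting material |
| 2 | iodomethane | CI | starting material |
| 3 | methyl 11,12-di-O-methylcarnosate | CC(C)c1c(OC)c(OC)c2c(c1)CC[C@@H]3[C@@]2(CCCC3(C)C)C(=O)OC | intermediate |
| 4 | 7-oxo ester | CC(C)c1c(OC)c(OC)c2c(c1)C(=O)C[C@@H]3[C@@]2(CCCC3(C)C)C(=O)OC | intermediate |
| 5 | 7,20-diol (C7 epimers) | CC(C)c1c(OC)c(OC)c2c(c1)C(O)C[C@@H]3[C@@]2(CCCC3(C)C)CO | intermediate |
| 6 | 7-oxo-20-ol | CC(C)c1c(OC)c(OC)c2c(c1)C(=O)C[C@@H]3[C@@]2(CCCC3(C)C)CO | intermediate |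
| 7 | pentafluorophenyl chlorothionoformate | S=C(Cl)Oc1c(F)c(F)c(F)c(F)c1F | starting material |
| 8 | C20 pentafluorophenyl thionocarbonate | CC(C)c1c(OC)c(OC)c2c(c1)C(=O)C[C@@H]3[C@@]2(CCCC3(C)C)COC(=S)Oc4c(F)c(F)c(F)c(F)c4F | intermediate |
| 9 | 11,12-dimethoxy icetexane hemiketal | COc1c(C(C)C)cc2c(C[C@@]34CCCC(C)(C)[C@@H]3C[C@]2(O)O4)c1OC | intermediate |
| 10 | (+)-komaroviquinone | COC1=C(C(C)C)C(=O)C2=C(C[C@@]34CCCC(C)(C)[C@@H]3C[C@]2(O)O4)C1=O | target |

## Totals
Total steps: 7. Longest linear sequence: 7, from carnosic acid.

## Steps most likely to fail
1. **Step 6 (new reaction).**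
   - Risks: slow C–O scission of a primary thionocarbonate; H-abstraction by the C20 radical to give the 20-methyl compound; E1 loss from the C10 cation, where the Δ5(10) alkene would erase C5; imperfect facial selectivity at C10.
   - Fallback (known chemistry): the ionic biomimetic shift. Mesylate or triflate the C20–OH of 6 and solvolyse in buffered aqueous medium. This is a Wagner–Meerwein 1,2-aryl migration through a phenonium ion with anti capture by water, and it gives the 10β-ol, which closes to 9.
   - If the 7-ketone retards ionisation, run the shift with C7 as a silyl-protected alcohol, then deprotect and oxidise C7 to the ketone.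
2. **Step 7.**
   - Risks: a 1,2-dimethoxyarene may give the 11,12-o-quinone or side-chain oxidation instead of C14 hydroxylation.
   - Fallback: cleave the 11-OMe nucleophilically (EtSNa, DMF) and oxidise the free 11-phenol with Fremy's salt (Teuber oxidation) or Co(salen)/O2.
   - If mono-demethylation is unselective, install the C14 oxygen early (NBS at C14 of 3, then Cu-catalysed methoxylation). The route then finishes with the standard CAN oxidation of a 1,4-dimethoxyarene.
3. **Step 2.**
   - Risks: competing oxidation at the isopropyl methine, or over-oxidation at C6.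
   - Fallback: avoid C–H oxidation and use the catechol instead. Oxidise 1 with Ag2O to the o-quinone, which tautomerises to the quinone methide and lactonises at C7 to give carnosol. O-methylation followed by LiAlH4 gives the same diol 5 in the same number of steps.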